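## Retrosynthetic overview
1. In biogenetic numbering (ring = C1–C14, carbinol = C15) the target is (14R,15S). C1 and OH lie syn along the C13–C16 zigzag, so the stereodiad comes from a cis (Z-derived) 14,15-epoxide opened at C14 with inversion by a C1 carbanion. The trans epoxide would give the wrong diastereomer.
2. Last C–C bond is C16–C17, made from lithiated geranyl sulfone and a 15,16-epoxide. One reductive step then removes both sulfur groups.
3. The only ring (14-membered) closes by intramolecular epoxide opening, C1 to C14, with a phenylthio-stabilised allyl anion.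
4. The epoxide comes from Sharpless epoxidation with L-(+)-DET of a (14Z)-16-hydroxygeranylgeranyl unit. This one step sets both stereocentres.
5. The Z-allylic alcohol comes from a B-alkyl Suzuki coupling of a farnesyl-acetate-derived 1,3-diene (SeO2, MnO2, Wittig) with (Z)-3-iodo-2-methylprop-2-en-1-ol.

Assumption: compounds 1, 5 and 13 are taken as catalogue chemicals, and biogenetic numbering C1–C24 is used in the explanations.

## Route

**Step 1**
Reactants: 1, (2E,6E)-farnesyl acetate
Product: 2, (2E,6E,10E)-12-hydroxyfarnesyl acetate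
Conditions: SeO2 (0.3 equiv), t-BuOOH, salicylic acid (cat.), CH2Cl2, 0 °C to rt
Reagents that add atoms: t-BuOOH, CC(C)(C)OO, with SeO2, O=[Se]=O (oxygen source)
Why: Sharpless-type SeO2 allylic oxidation (ene reaction then [2,3]-shift) hydroxylates only the E-methyl of the electron-rich terminal olefin, which fixes the 10E geometry.

**Step 2**
Reactants: 2
Product: 3, (2E,6E,10E)-12-oxofarnesyl acetate (enal)
Conditions: MnO2, CH2Cl2, rt
Reagents that add atoms: none
Why: MnO2 oxidises the allylic alcohol chemoselectively and leaves the acetate and olefin geometry untouched, and any enal over-oxidised in step 1 is pooled here.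

**Step 3**
Reactants: 3
Product: 4, (2E,6E,10E)-3,7,11-trimethyltrideca-2,6,10,12-tetraen-1-yl acetate
Conditions: Ph3PCH3Br, n-BuLi (1.1 equiv ylide), THF, −78 to 0 °C
Reagents that add atoms: methyltriphenylphosphonium bromide, C[P+](c1ccccc1)(c1ccccc1)c1ccccc1.[Br-] (adds CH2 = C13)
Why: Wittig methylenation of the reactive enal is much faster than ylide attack on the acetate at low temperature and gives the terminal 1,3-diene.

**Step 4**
Reactants: 5, propargyl alcohol
Product: 6, (Z)-3-iodo-2-methylprop-2-en-1-ol
Conditions: MeMgBr (3 equiv), CuI, Et2O/THF, −10 °C to rt; then I2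
Reagents that add atoms: MeMgBr, C[Mg]Br; iodine, II
Why: Cu-catalysed anti-carbomagnesiation through the chelated magnesium alkoxide followed by iodinolysis places I cis to CH2OH, so only the Z-iodide forms.

**Step 5**
Reactants: 4 and 6
Product: 7, (2E,6E,10E,14Z)-16-hydroxygeranylgeranyl acetate
Conditions: 9-BBN, THF, 0 °C to rt; then 6, PdCl2(dppf), AsPh3, Cs2CO3, DMF/H2O, rt
Reagents that add atoms: none (9-BBN delivers only H)
Why: 9-BBN hydroborates only the monosubstituted vinyl terminus (B on C13), and the B-alkyl Suzuki–Miyaura coupling retains the vinyl iodide geometry, so C13 ends up cis to C16.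

**Step 6**
Reactants: 7
Product: 8, (14R,15S)-14,15-epoxy-16-hydroxy acetate (cis-epoxide)
Conditions: Ti(OiPr)4, L-(+)-DET, t-BuOOH (decane), 4 Å MS, CH2Cl2, −20 °C
Reagents that add atoms: t-BuOOH, CC(C)(C)OO
Why: Sharpless asymmetric epoxidation is hydroxyl-directed, so only the allylic-alcohol olefin reacts, and L-(+)-DET gives the (2S,3R)-epoxy alcohol, which sets C15 (S, final) and C14 (to be inverted in step 9).

**Step 7**
Reactants: 8
Product: 9, epoxy diol (free C1–OH and C16–OH)
Conditions: K2CO3, MeOH, 0 °C
Reagents that add atoms: none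
Why: Mild methanolysis removes the acetate without epoxide opening or Payne migration.

**Step 8**
Reactants: 9
Product: 10, C1 phenyl sulfide of the epoxy alcohol
Conditions: PhSSPh (1.1 equiv), n-Bu3P (1.1 equiv), THF, 0 °C
Reagents that add atoms: diphenyl disulfide, c1ccc(cc1)SSc1ccccc1
Why: In the Hata sulfenylation the unhindered allylic C1 oxyphosphonium is displaced quickly by SN2, whereas the neopentyl-like C16–OH next to the quaternary epoxide carbon is not.

**Step 9**
Reactants: 10
Product: 11, macrocyclic 15,16-diol carrying SPh on ring C2 (= biogenetic C1), as an epimer mixture at that carbon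
Conditions: n-BuLi (2.3 equiv), DABCO, THF (about 2 mM), −78 to −20 °C
Reagents that add atoms: none
Why: The α-thio allyllithium attacks α-selectively at the less substituted epoxide carbon C14 by SN2 with inversion, closing the 14-ring with the C15–O bond intact and giving the required syn C14/C15 relationship, and the SPh-bearing centre is erased later.

**Step 10**
Reactants: 11
Product: 12, macrocyclic 15,16-epoxide (2-methyl-2-ring-oxirane)
Conditions: TsCl, Et3N, DMAP (cat.), CH2Cl2, 0 °C; then K2CO3, MeOH, rt
Reagents that add atoms: none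
Why: Selective primary tosylation followed by Williamson closure from the tertiary alkoxide breaks no bond at C15, so its configuration is retained.

**Step 11**
Reactants: 13, geranyl bromide
Product: 14, geranyl phenyl sulfone
Conditions: PhSO2Na, DMF, rt
Reagents that add atoms: sodium benzenesulfinate, [Na+].[O-]S(=O)c1ccccc1
Why: S-alkylation of the sulfinate by SN2 on the allylic bromide retains the E geometry.

**Step 12**
Reactants: 12 and 14
Product: 15, tertiary alcohol bearing C17–SO2Ph and ring SPh
Conditions: 14 (2 equiv), n-BuLi, THF/HMPA, −78 °C; then 12, warm to rt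
Reagents that add atoms: none
Why: The α-sulfonyl allyl carbanion opens the 2,2-disubstituted epoxide at its CH2 (C16), installing the tail without touching C14 or C15, and the ring sulfide is far too weakly acidic to interfere.

**Step 13**
Reactants: 15
Product: 16, colleterpenol
Conditions: Li, EtNH2/THF, −78 °C; NH4Cl quench
Reagents that add atoms: none
Why: Dissolving-metal cleavage removes both head-type allylic C–S bonds, and the allyl anions protonate at the less substituted terminus (C1 and C17), which keeps the E-trisubstituted olefins and leaves both stereocentres untouched.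

## Compound list
| No. | Name | SMILES | Role |
|---|---|---|---|
| 1 | (2E,6E)-farnesyl acetate | CC(=O)OC/C=C(\C)CC/C=C(\C)CCC=C(C)C | starting material |
| 2 | (2E,6E,10E)-12-hydroxy-3,7,11-trimethyldodeca-2,6,10-trien-1-yl acetate | CC(=O)OC/C=C(\C)CC/C=C(\C)CC/C=C(\C)CO | intermediate |
| 3 | (2E,6E,10E)-3,7,11-trimethyl-12-oxododeca-2,6,10-trien-1-yl acetate | CC(=O)OC/C=C(\C)CC/C=C(\C)CC/C=C(\C)C=O | intermediate |
| 4 | (2E,6E,10E)-3,7,11-trimethyltrideca-2,6,10,12-tetraen-1-yl acetate | CC(=O)OC/C=C(\C)CC/C=C(\C)CC/C=C(\C)C=C | intermediate |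
| 5 | propargyl alcohol | C#CCO | starting material |
| 6 | (Z)-3-iodo-2-methylprop-2-en-1-ol | OC/C(C)=C\I | intermediate |
| 7 | (2E,6E,10E,14Z)-16-hydroxy-3,7,11,15-tetramethylhexadeca-2,6,10,14-tetraen-1-yl acetate | CC(=O)OC/C=C(\C)CC/C=C(\C)CC/C=C(\C)CC/C=C(/C)CO | intermediate |
| 8 | (2E,6E,10E)-13-[(2R,3S)-3-(hydroxymethyl)-3-methyloxiran-2-yl]-3,7,11-trimethyltrideca-2,6,10-trien-1-yl acetate | CC(=O)OC/C=C(\C)CC/C=C(\C)CC/C=C(\C)CC[C@H]1O[C@@]1(C)CO | intermediate |
| 9 | (2E,6E,10E)-13-[(2R,3S)-3-(hydroxymethyl)-3-methyloxiran-2-yl]-3,7,11-trimethyltrideca-2,6,10-trien-1-ol | OC/C=C(\C)CC/C=C(\C)CC/C=C(\C)CC[C@H]1O[C@@]1(C)CO | intermediate |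
| 10 | {(2S,3R)-2-methyl-3-[(3E,7E,11E)-3,7,11-trimethyl-13-(phenylsulfanyl)trideca-3,7,11-trien-1-yl]oxiran-2-yl}methanol | c1ccccc1SC/C=C(\C)CC/C=C(\C)CC/C=C(\C)CC[C@H]1O[C@@]1(C)CO | intermediate |
| 11 | (2R)-2-[(1S,3E,7E,11E)-4,8,12-trimethyl-2-(phenylsulfanyl)cyclotetradeca-3,7,11-trien-1-yl]propane-1,2-diol (ring C2 epimers) | OC[C@](C)(O)[C@H]1C(Sc2ccccc2)/C=C(\C)CC/C=C(\C)CC/C=C(\C)CC1 | intermediate |
| 12 | (2R)-2-methyl-2-[(1S,3E,7E,11E)-4,8,12-trimethyl-2-(phenylsulfanyl)cyclotetradeca-3,7,11-trien-1-yl]oxirane | C1O[C@]1(C)[C@H]2C(Sc3ccccc3)/C=C(\C)CC/C=C(\C)CC/C=C(\C)CC2 | intermediate |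
| 13 | geranyl bromide | CC(C)=CCC/C(C)=C/CBr | starting material |
| 14 | geranyl phenyl sulfone | CC(C)=CCC/C(C)=C/CS(=O)(=O)c1ccccc1 | intermediate |
| 15 | (2S,5E)-6,10-dimethyl-4-(phenylsulfonyl)-2-[(1S,3E,7E,11E)-4,8,12-trimethyl-2-(phenylsulfanyl)cyclotetradeca-3,7,11-trien-1-yl]undeca-5,9-dien-2-ol (epimers at both S-bearing carbons) | CC(C)=CCC/C(C)=C/C(S(=O)(=O)c1ccccc1)C[C@](C)(O)[C@H]1C(Sc2ccccc2)/C=C(\C)CC/C=C(\C)CC/C=C(\C)CC1 | intermediate |
| 16 | colleterpenol, (2S,5E)-6,10-dimethyl-2-[(1R,3E,7E,11E)-4,8,12-trimethylcyclotetradeca-3,7,11-trien-1-yl]undeca-5,9-dien-2-ol | CC(C)=CCC/C(C)=C/CC[C@](C)(O)[C@H]1C/C=C(\C)CC/C=C(\C)CC/C=C(\C)CC1 | target |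

The R/S labels at C14 and C15 change between 8–15 and 16 only because CIP priorities change (S, O and C neighbours). The spatial arrangement changes once, by inversion at C14 in step 9.

## Totals
- **Total steps:** 13
- **Longest linear sequence:** 11 (steps 1, 2, 3, 5, 6, 7, 8, 9, 10, 12, 13)

## Three steps most likely to fail
1. **Step 9, macrocyclisation.** The risks are a hindered epoxide, the free C16 alkoxide and oligomerisation.
   - Fallback: switch to the other stereochemically valid disconnection.
   - Use (E,E)-farnesol-derived trans-epoxy alcohol as the C1/C14–C24 unit and join its CH2 (C1) to a C2 alkenyl cuprate.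
   - Open C14 intermolecularly with excess LiCH2SO2Ph (= C13).
   - Close the ring by the classical intramolecular alkylation of the C13 sulfonyl carbanion with a C12 allylic chloride, then desulfonylate.
2. **Step 6, Sharpless epoxidation of a Z-allylic alcohol.** The reaction is slow and ee is likely only about 85–90 %.
   - Fallback: add a resolution instead of relying on the catalyst.
   - Esterify the primary OH of diol 11 with (1S)-camphanic chloride, separate the diastereomeric esters, and saponify before step 10.
3. **Step 13, double dissolving-metal desulfurisation.** The risks are olefin transposition and E/Z leakage.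
   - Fallback: change the mechanism to π-allyl-palladium hydride delivery.
   - Oxidise the ring sulfide of 15 to the sulfone with Mo(VI)/H2O2, then remove both allylic sulfones with PdCl2(dppp)/LiHBEt3. Hydride adds at the less substituted terminus, so olefin position and geometry are retained.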